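# Proposed synthesis of (2S)-5,7-dihydroxy-2-(7-hydroxy-2,2-dimethyl-2H-chromen-6-yl)-8-(3-hydroxy-3-methylbutyl)chroman-4-one (17)

Abbreviations: TBS = tert-butyldimethylsilyl; DBU = 1,8-diazabicyclo[5.4.0]undec-7-ene; DIAD = diisopropyl azodicarboxylate; DDQ = 2,3-dichloro-5,6-dicyano-1,4-benzoquinone; EDDA = ethylenediammonium diacetate.

## The problem

The target 17 is a (2S)-flavanone. A phloroglucinol-type ring A is fused through O1 and C4 to the dihydropyranone ring C, and C2 carries a resorcinol-type ring B that is itself fused at C4′–C5′ to a 2,2-dimethyl-2H-pyran (ring D). Ring A is fully differentiated, with free hydroxyls at C5 and C7 and a 3-hydroxy-3-methylbutyl chain at C8, so the oxygen that becomes O1 must be singled out among three phenolic oxygens, next to the chain. C2 is the only stereocentre and nothing in the molecule can relay chirality to it, so it must be set by a catalyst. Once set it is fragile: it is β to the C4 ketone, so base opens ring C by a retro-oxa-Michael reaction, and it is benzylic to a ring with an ortho hydroxyl and a para ether oxygen, so acid ionises C2–O1. The tertiary alcohol lies ortho to the C7 hydroxyl and would close to a 2,2-dimethylchroman or dehydrate under protic acid. The chromene double bond rules out hydrogenolysis and any late alkene hydration. These constraints call for protecting groups that leave under neutral or buffered conditions and for a ring C closure that creates C2 late. The feature that offers such a closure is that C2 is an ether carbon flanked by O1 and by C1′ of ring B, whose C2′ hydroxyl and C4′ oxygen make a hydride at C2 easy to remove, while C3 is the enolisable α-carbon of the C4 aryl ketone. A CH2 group at C2 can therefore be oxidised to an ortho-quinone methide and attacked by the enol of an acetyl group.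

## Retrosynthesis

**17 from 16.** The last operation should only uncover hydroxyls. Cutting two O–Si bonds leads from 17 back to the 5,7-bis-TBS ether 16. Silyl ethers are preferred because they leave with buffered fluoride; acetal protection would need protic acid (tertiary alcohol, C2–O1) and benzyl protection hydrogenolysis (chromene). The tertiary alcohol and the ring B phenol are carried free, so 16 differs from 17 only by the two silyl groups. The forward step must cleave two aryl silyl ethers without leaving a persistent phenoxide.

**16 from 14 via 15.** Ring C is opened at C2–C3. Cutting O1–C2 would call for an oxa-Michael closure that is reversible and hard to render enantioselective with so electron-rich a ring B. Cutting O1–C8a would call for nucleophilic aromatic substitution on an electron-rich ring A. Cutting C4–C4a would call for an acylation of ring A with C2 already in place. Only the C2–C3 cut gives an achiral precursor, the aryl benzyl ether 14, in which C2 is a CH2 group and C3 the methyl of an acetyl group. In the forward sense a quinone oxidant removes hydride from that CH2 to give the ortho-quinone methide 15, and a chiral phosphoric acid steers the acetyl enol onto C2. The C–C bond, ring C and the stereocentre then arise together. The step must abstract hydride at the right benzylic carbon, favour C- over O-attack of the enol, distinguish the faces of a planar C2 and stop before 16 is oxidised further. The free C2′ hydroxyl of 14 is kept on purpose: it is the source of 15 and the hydrogen-bonding handle for the catalyst.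

**14 from 13, and 13 from 5 and 12.** Ether 14 is cut at the O–CH2 bond into the ring A phenol 5 and the ring B benzylic alcohol 12. A Mitsunobu coupling is chosen over base-mediated alkylation, because halide activation of so electron-rich a benzylic position invites ionisation and base endangers the aryl silyl ethers. The ring B phenol cannot be free during the coupling, since activating a benzylic hydroxyl next to a free phenol would trigger quinone methide formation. It is therefore carried as the allyl ether in 12 and 13 and released from 13 by zerovalent palladium, which is neutral and orthogonal to the silyl ethers. The cut divides the molecule into two halves of similar size. It asks the forward reaction to etherify a hydrogen-bonded, ortho-flanked phenol beside a tertiary alcohol, which is too hindered and too weakly acidic to interfere.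

**5 from 4, 4 from 3, 3 from 1 and 2.** In 5 the tertiary C–OH bond is cut first: 5 is the Markovnikov hydrate of the prenyl group of 4. A radical (hydrogen-atom transfer) hydration is specified because a cationic one would be intercepted by the neighbouring phenol. The two O–Si bonds of 4 are then cut to give triol 3; selective silylation should leave free only the hydroxyl wedged between the prenyl and acetyl groups, which is the oxygen destined to become O1. Finally the aryl–CH2 bond of 3 is cut to 2,4,6-trihydroxyacetophenone 1 and prenyl bromide 2. The two free ring positions of 1 are equivalent, which removes the regiochemical question that would arise if the acetyl group were introduced after the chain.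

**12 from 11, 11 from 9 via 10, 9 from 8, 8 from 6 and 7.** Alcohol 12 is the reduction product of aldehyde 11. The formyl C–C bond of 11 is cut to aryllithium 10, which comes from bromide 9 by halogen–lithium exchange, and 9 is the allyl ether of bromochromenol 8. The pyran ring of 8 is cut at O1–C2 and C4–C4a to 4-bromoresorcinol 6 and 3-methylbut-2-enal 7. The bromine of 6 does double duty: it blocks the ring position that would compete in the annulation, and it marks C6 of 8 for the one-carbon unit. An electrophilic formylation without the halogen would have to choose between two positions ortho to the hydroxyl.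

## Roads not taken

**Alternative 1:** Ring A would be built last, by cutting C4a–C5. The precursor is the dihydropyranone A2, in which C2 already carries ring B and the future C8a carries a branched chain ending in a 2,2-dimethyl-1,3-dioxin-4-one. Heating A2 would expel acetone and unveil an acylketene. Its ketene carbon would acylate C4a, the α-carbon of the vinylogous ester, and enolisation would aromatise the new ring to give A1 with the C5 and C7 hydroxyls free.
- Merits: no selective protection of a phloroglucinol is needed; the C2 stereocentre would come from an asymmetric hetero-Diels–Alder reaction, a well-established catalytic process; dioxinone thermolysis with aromatisation is a known reaction type.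
- Weak points: A2 is a long synthesis in itself, because one carbon must be joined to the dihydropyranone, the dioxinone and the silyloxy chain. The α-carbon of a vinylogous ester is a weak nucleophile for an acylketene that can also dimerise. The electron-rich aryl group at C2 makes ring opening of the dihydropyranone, and loss of configuration, a real risk at the thermolysis temperature. A1 would still need acid to remove its methoxymethyl group, next to the tertiary alcohol.
- Comparison: this road is better than the chosen one in the pedigree of its stereocentre and in the way ring A is differentiated. The chosen plan sets against it two aromatic fragments made in three and four steps from commercial phenols and an endgame without acid, at the price of a key step without direct precedent.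

**Alternative 2:** Ring C would be closed at C3=C4 by ring-closing metathesis. The precursor A4 carries ring B and a vinyl group on the future C2 as a secondary allylic aryl ether, and the acetyl group as its TBS enol ether. A second-generation Grubbs catalyst would join the two terminal alkenes with loss of ethylene and deliver the silyl enol ether A3, hydrolysed later to the ketone.
- Merits: olefin metathesis is a mature, neutral ring closure; the configuration at C2 is fixed before ring closure; the ketone emerges masked.
- Weak points: the enol ether alkene is 1,1-disubstituted and flanked by two ortho substituents, so the closure will be slow. The cis-styrenyl alkene of ring D is a second site for the ruthenium carbene. The C2–H bond of A4 and A3 is allylic, benzylic and α to oxygen, so ruthenium hydride-mediated alkene migration would erase the stereocentre. A4 itself demands the enantioselective formation of a secondary, doubly activated aryl ether on a hindered phenol, a bond that tends to form through an ionised, racemising pathway. Three methoxymethyl ethers and a triethylsilyl ether again need acid at the end.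
- Comparison: the ring closure here is known chemistry, which the chosen plan cannot claim. The stereochemical problem is however only moved into the preparation of A4, whereas the chosen plan needs a primary benzylic ether, with no stereochemistry in the coupling, and creates stereocentre and ring in one operation.

**Alternative 3:** Ring C would be closed at O1–C8a. The precursor A6 is a β-hydroxy ketone whose carbinol carbon is the future C2 and whose ring A carries fluorine at the future C8a. Deprotonation (KN(SiMe3)2 or Cs2CO3) and intramolecular nucleophilic aromatic substitution ortho to the ketone would give the fully protected flavanone A5.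
- Merits: the C2–O bond is made before ring closure and never broken, so a stereocentre set by an established asymmetric aldol reaction or ketone reduction is carried through unchanged. In certainty of configuration this road is superior to the chosen one.
- Weak points: the fluoroarene of A6 is electron-rich (two acetal oxygens and an alkyl group) and is activated by a single acyl group, so the substitution needs strong base or heat. Under those conditions a β-hydroxy ketone undergoes retro-aldol cleavage and E1cB dehydration. The fluorinated ring A cannot be derived from 1 and must be built separately. A5 again needs acidic deprotection.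
- Comparison: the chosen plan gives up the security of a preformed stereocentre. It sets against this a ring A that comes directly from 1, intermediates without a base-labile aldol unit, a shorter sequence and a neutral final step.

Key step: step 10

Assumption: the (R)-enantiomer of the phosphoric acid TRIP (3,3′-bis(2,4,6-triisopropylphenyl)-1,1′-binaphthyl-2,2′-diyl hydrogen phosphate) is taken to give the (2S)-product in step 10; should the sense of induction be the opposite, the (S)-acid is used and nothing else changes.

## Route

Step 1
Reactants: 1 2,4,6-trihydroxyacetophenone; 2 1-bromo-3-methylbut-2-ene (prenyl bromide)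
Product: 3 1-[2,4,6-trihydroxy-3-(3-methylbut-2-en-1-yl)phenyl]ethanone
Conditions: DBU, THF, rt
Reagents that add atoms: none
Why: Base-mediated C-alkylation of the ambident phloroglucinol anion by a soft allylic bromide; the two free ring positions of 1 are equivalent, so only one mono-C-prenyl product can form, and a slight deficit of 2 limits double alkylation.

Step 2
Reactants: 3 1-[2,4,6-trihydroxy-3-(3-methylbut-2-en-1-yl)phenyl]ethanone
Product: 4 1-[4,6-bis(tert-butyldimethylsilyloxy)-2-hydroxy-3-(3-methylbut-2-en-1-yl)phenyl]ethanone
Conditions: TBSCl (2.1 equiv), imidazole, CH2Cl2, 0 °C → rt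
Reagents that add atoms: tert-butyldimethylsilyl chloride, CC(C)(C)[Si](C)(C)Cl
Why: Selective silylation; the unchelated 4-hydroxyl reacts first and, of the two hydroxyls hydrogen-bonded to the acetyl group, the one flanked only by hydrogen is silylated, while the one wedged between the prenyl and acetyl groups (the future O1) stays free.

Step 3
Reactants: 4 1-[4,6-bis(tert-butyldimethylsilyloxy)-2-hydroxy-3-(3-methylbut-2-en-1-yl)phenyl]ethanone
Product: 5 1-[4,6-bis(tert-butyldimethylsilyloxy)-2-hydroxy-3-(3-hydroxy-3-methylbutyl)phenyl]ethanone
Conditions: Co(acac)2 (cat.), PhSiH3, O2 (1 atm), THF, rt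
Reagents that add atoms: dioxygen, O=O
Why: Mukaiyama hydration; hydrogen-atom transfer from a cobalt hydride gives the tertiary radical, which is trapped by O2 and reduced to the Markovnikov alcohol, so no carbocation forms that the neighbouring phenol could capture as a chroman, and the ketone and aryl silyl ethers are left alone.

Step 4
Reactants: 6 4-bromobenzene-1,3-diol (4-bromoresorcinol); 7 3-methylbut-2-enal
Product: 8 6-bromo-2,2-dimethyl-2H-chromen-7-ol
Conditions: EDDA (cat.), toluene, reflux
Reagents that add atoms: none
Why: Amine salt-catalysed condensation of the enal at the ring carbon ortho to one hydroxyl and para to the other, then oxa-6π electrocyclisation of the dienone; bromine blocks C4 of 6 and the position between the two hydroxyls is the more hindered, so the pyran ring should form in the linear sense.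

Step 5
Reactants: 8 6-bromo-2,2-dimethyl-2H-chromen-7-ol
Product: 9 6-bromo-2,2-dimethyl-7-(prop-2-en-1-yloxy)-2H-chromene
Conditions: allyl bromide, K2CO3, acetone, reflux
Reagents that add atoms: allyl bromide (3-bromoprop-1-ene), C=CCBr
Why: Williamson etherification of the phenol; the allyl ether withstands the organolithium step and is later removed under neutral conditions.

Step 6
Reactants: 9 6-bromo-2,2-dimethyl-7-(prop-2-en-1-yloxy)-2H-chromene
Product: 11 2,2-dimethyl-7-(prop-2-en-1-yloxy)-2H-chromene-6-carbaldehyde, via aryllithium 10 (not isolated)
Conditions: n-BuLi, THF, –78 °C; DMF, –78 → 0 °C; H2O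
Reagents that add atoms: n-butyllithium, [Li]CCCC (supplies the lithium of 10); N,N-dimethylformamide, CN(C)C=O (supplies the formyl group of 11)
Why: Bromine–lithium exchange at –78 °C is faster than any reaction of butyllithium with the allyl ether, and the aryllithium is formylated by DMF (Bouveault-type formylation), which places the carbon at C6.

Step 7
Reactants: 11 2,2-dimethyl-7-(prop-2-en-1-yloxy)-2H-chromene-6-carbaldehyde
Product: 12 [2,2-dimethyl-7-(prop-2-en-1-yloxy)-2H-chromen-6-yl]methanol
Conditions: NaBH4, MeOH, 0 °C
Reagents that add atoms: none
Why: Borohydride reduction of the aryl aldehyde to the primary benzylic alcohol; the chromene and the allyl ether are inert.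

Step 8
Reactants: 5 1-[4,6-bis(tert-butyldimethylsilyloxy)-2-hydroxy-3-(3-hydroxy-3-methylbutyl)phenyl]ethanone; 12 [2,2-dimethyl-7-(prop-2-en-1-yloxy)-2H-chromen-6-yl]methanol
Product: 13 1-[4,6-bis(tert-butyldimethylsilyloxy)-2-{[2,2-dimethyl-7-(prop-2-en-1-yloxy)-2H-chromen-6-yl]methoxy}-3-(3-hydroxy-3-methylbutyl)phenyl]ethanone
Conditions: PPh3, DIAD, THF, 0 °C → rt
Reagents that add atoms: none
Why: Mitsunobu etherification; the primary benzylic alcohol is activated as its oxyphosphonium salt and displaced by the acidic phenol of 5, the tertiary alcohol is neither acidic nor accessible enough to take part, and no base or benzylic halide is needed.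

Step 9
Reactants: 13 1-[4,6-bis(tert-butyldimethylsilyloxy)-2-{[2,2-dimethyl-7-(prop-2-en-1-yloxy)-2H-chromen-6-yl]methoxy}-3-(3-hydroxy-3-methylbutyl)phenyl]ethanone
Product: 14 1-[4,6-bis(tert-butyldimethylsilyloxy)-2-[(7-hydroxy-2,2-dimethyl-2H-chromen-6-yl)methoxy]-3-(3-hydroxy-3-methylbutyl)phenyl]ethanone
Conditions: Pd(PPh3)4 (cat.), morpholine, THF, rt
Reagents that add atoms: none
Why: Tsuji–Trost deallylation; zerovalent palladium ionises the aryl allyl ether and morpholine traps the allyl fragment, while the endocyclic allylic C–O bond of the chromene lies near the plane of its alkene and is not ionised, and the silyl ethers and the benzylic aryl ether are untouched.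

Step 10
Reactants: 14 1-[4,6-bis(tert-butyldimethylsilyloxy)-2-[(7-hydroxy-2,2-dimethyl-2H-chromen-6-yl)methoxy]-3-(3-hydroxy-3-methylbutyl)phenyl]ethanone
Product: 16 (2S)-5,7-bis(tert-butyldimethylsilyloxy)-2-(7-hydroxy-2,2-dimethyl-2H-chromen-6-yl)-8-(3-hydroxy-3-methylbutyl)-2,3-dihydro-4H-chromen-4-one, via ortho-quinone methide 15 (not isolated)
Conditions: DDQ (1.05 equiv), (R)-TRIP (10 mol%), 4 Å molecular sieves, CH2Cl2, –40 → –20 °C
Reagents that add atoms: none
Why: Proposed new method: DDQ removes hydride from the ArOCH2Ar carbon of 14 and proton loss from the ortho phenol gives the aryloxy-substituted ortho-quinone methide 15; the chiral phosphoric acid hydrogen-bonds or protonates the quinone methide oxygen (a contact ion pair with the benzylic oxocarbenium form) while its phosphoryl oxygen accepts the hydroxyl of the acetyl enol, and the enol carbon C3 adds to C2. The closest known reaction types are DDQ-mediated oxidative C–H cleavage of benzylic ethers with intramolecular capture by an enol derivative, and phosphoric acid-catalysed enantioselective additions of carbon nucleophiles to ortho-quinone methides; neither has been shown for an aryl benzyl ether with a free ketone as pronucleophile. Ring C closes in a 6-exo-trig (enolendo) mode onto the exocyclic C2=C1′ bond of 15, and rearomatisation of ring B returns the 2′-hydroxyl. The C2 stereocentre is set by the catalyst alone, whose 3,3′-aryl groups shield one face of the planar C2 in the doubly hydrogen-bonded transition state; the (2S) sense is the assumption stated above. Site selectivity of hydride abstraction is secured by the substrate, since the other benzylic CH2 sits on ring A, which is deactivated by the acetyl group and has no free phenol, and the chromene has no abstractable hydride. Attack through oxygen would give a cyclic enol acetal that re-ionises under the acid and funnels to the C–C bonded ketone in the manner of a Petasis–Ferrier rearrangement. Molecular sieves exclude water, which would hydrolyse 15 (oxidative debenzylation), and one equivalent of DDQ at low temperature avoids further dehydrogenation of 16.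

Step 11
Reactants: 16 (2S)-5,7-bis(tert-butyldimethylsilyloxy)-2-(7-hydroxy-2,2-dimethyl-2H-chromen-6-yl)-8-(3-hydroxy-3-methylbutyl)-2,3-dihydro-4H-chromen-4-one
Product: 17 (2S)-5,7-dihydroxy-2-(7-hydroxy-2,2-dimethyl-2H-chromen-6-yl)-8-(3-hydroxy-3-methylbutyl)-2,3-dihydro-4H-chromen-4-one
Conditions: n-Bu4NF, AcOH, THF, 0 °C
Reagents that add atoms: none
Why: Fluoride-mediated cleavage of the two aryl silyl ethers; acetic acid buffers the phenoxides so that neither retro-oxa-Michael opening of ring C nor ionisation at C2 can racemise the stereocentre, and the tertiary alcohol and chromene are unaffected.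

## Compound list

1 | 2,4,6-trihydroxyacetophenone | CC(=O)c1c(O)cc(O)cc1O | starting material
2 | 1-bromo-3-methylbut-2-ene (prenyl bromide) | CC(C)=CCBr | starting material
3 | 1-[2,4,6-trihydroxy-3-(3-methylbut-2-en-1-yl)phenyl]ethanone | CC(=O)c1c(O)cc(O)c(CC=C(C)C)c1O | intermediate
4 | 1-[4,6-bis(tert-butyldimethylsilyloxy)-2-hydroxy-3-(3-methylbut-2-en-1-yl)phenyl]ethanone | CC(=O)c1c(O[Si](C)(C)C(C)(C)C)cc(O[Si](C)(C)C(C)(C)C)c(CC=C(C)C)c1O | intermediate
5 | 1-[4,6-bis(tert-butyldimethylsilyloxy)-2-hydroxy-3-(3-hydroxy-3-methylbutyl)phenyl]ethanone | CC(=O)c1c(O[Si](C)(C)C(C)(C)C)cc(O[Si](C)(C)C(C)(C)C)c(CCC(C)(C)O)c1O | intermediate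
6 | 4-bromobenzene-1,3-diol (4-bromoresorcinol) | Oc1ccc(Br)c(O)c1 | starting material
7 | 3-methylbut-2-enal | CC(C)=CC=O | starting material
8 | 6-bromo-2,2-dimethyl-2H-chromen-7-ol | CC1(C)C=Cc2cc(Br)c(O)cc2O1 | intermediate
9 | 6-bromo-2,2-dimethyl-7-(prop-2-en-1-yloxy)-2H-chromene | CC1(C)C=Cc2cc(Br)c(OCC=C)cc2O1 | intermediate
10 | [2,2-dimethyl-7-(prop-2-en-1-yloxy)-2H-chromen-6-yl]lithium | CC1(C)C=Cc2cc([Li])c(OCC=C)cc2O1 | intermediate (not isolated)
11 | 2,2-dimethyl-7-(prop-2-en-1-yloxy)-2H-chromene-6-carbaldehyde | CC1(C)C=Cc2cc(C=O)c(OCC=C)cc2O1 | intermediate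
12 | [2,2-dimethyl-7-(prop-2-en-1-yloxy)-2H-chromen-6-yl]methanol | CC1(C)C=Cc2cc(CO)c(OCC=C)cc2O1 | intermediate
13 | 1-[4,6-bis(tert-butyldimethylsilyloxy)-2-{[2,2-dimethyl-7-(prop-2-en-1-yloxy)-2H-chromen-6-yl]methoxy}-3-(3-hydroxy-3-methylbutyl)phenyl]ethanone | CC(=O)c1c(O[Si](C)(C)C(C)(C)C)cc(O[Si](C)(C)C(C)(C)C)c(CCC(C)(C)O)c1OCc1cc2C=CC(C)(C)Oc2cc1OCC=C | intermediate
14 | 1-[4,6-bis(tert-butyldimethylsilyloxy)-2-[(7-hydroxy-2,2-dimethyl-2H-chromen-6-yl)methoxy]-3-(3-hydroxy-3-methylbutyl)phenyl]ethanone | CC(=O)c1c(O[Si](C)(C)C(C)(C)C)cc(O[Si](C)(C)C(C)(C)C)c(CCC(C)(C)O)c1OCc1cc2C=CC(C)(C)Oc2cc1O | intermediate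
15 | 6-{[2-acetyl-3,5-bis(tert-butyldimethylsilyloxy)-6-(3-hydroxy-3-methylbutyl)phenoxy]methylidene}-2,2-dimethyl-2H-chromen-7(6H)-one (ortho-quinone methide, alkene geometry undefined) | CC(=O)c1c(O[Si](C)(C)C(C)(C)C)cc(O[Si](C)(C)C(C)(C)C)c(CCC(C)(C)O)c1OC=C1C=C2C=CC(C)(C)OC2=CC1=O | intermediate (not isolated)
16 | (2S)-5,7-bis(tert-butyldimethylsilyloxy)-2-(7-hydroxy-2,2-dimethyl-2H-chromen-6-yl)-8-(3-hydroxy-3-methylbutyl)-2,3-dihydro-4H-chromen-4-one | CC(C)(O)CCc1c(O[Si](C)(C)C(C)(C)C)cc(O[Si](C)(C)C(C)(C)C)c2c1O[C@H](c1cc3c(cc1O)OC(C)(C)C=C3)CC2=O | intermediate
17 | (2S)-5,7-dihydroxy-2-(7-hydroxy-2,2-dimethyl-2H-chromen-6-yl)-8-(3-hydroxy-3-methylbutyl)-2,3-dihydro-4H-chromen-4-one | CC(C)(O)CCc1c(O)cc(O)c2c1O[C@H](c1cc3c(cc1O)OC(C)(C)C=C3)CC2=O | target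

## Step count and risks

Total step count: 11. Longest linear sequence: 8 steps (steps 4 to 11, from 6 to 17); the ring A branch (steps 1 to 3) joins at step 8.

**Step 10 (key step, proposed new method).**
- What may go wrong: enolisation of the ketone may be slow relative to consumption of the quinone methide by self-condensation or by cycloaddition with the chromene alkene of a second molecule. A racemic background closure, catalysed by the hydroquinone formed from the oxidant, would give poor facial selectivity. Further dehydrogenation across C2–C3 and hydrolytic loss of the benzylic ether through adventitious water are the other failure modes.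
- Fallback (known chemistry), setting out from 5 and 11 and returning at 16:
  - The trianion of 5 (LiN(SiMe3)2, THF, –78 °C) is added to aldehyde 11 to give the racemic aldol adduct F1.
  - Intramolecular Mitsunobu etherification of F1 (PPh3, DIAD, THF) closes ring C to the racemic allyl-protected flavanone F2.
  - Kinetic resolution of F2 by Noyori-type asymmetric transfer hydrogenation (RhCl[(R,R)-TsDPEN](C5Me5) or its mirror image, whichever consumes the (2R)-ketone; HCO2H, Et3N) is stopped near half conversion. It leaves the (2S)-ketone F3 and converts the other enantiomer into the cis-flavan-4-ol F4, which is removed by chromatography.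
  - Deallylation of F3 (Pd(PPh3)4, morpholine, THF) gives 16.

**Step 8 (Mitsunobu etherification).**
- What may go wrong: sluggish reaction of the hydrogen-bonded, ortho-flanked phenol, and ionisation of the activated benzylic oxyphosphonium species leading to C-benzylation of an electron-rich ring or to alkylation of the reduced azodicarboxylate.
- Fallback, setting out from 12 and returning at 13: 12 is converted with MsCl and Et3N in CH2Cl2 (in situ displacement of the mesylate by chloride) into the benzylic chloride F5. F5 then alkylates 5 under neutral conditions with Ag2O in CH2Cl2 to give 13.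

**Step 4 (chromene annulation).**
- What may go wrong: annulation at the ring position between the two hydroxyls (angular ring fusion), or oligomerisation of the enal with low conversion of the deactivated bromophenol.
- Fallback, setting out from 6 and returning at 8: Friedel–Crafts acylation and oxa-Michael closure of 6 with 3-methylbut-2-enoic acid in P2O5/MeSO3H gives the chromanone F6, whose regiochemistry is fixed by acylation para to a hydroxyl. NaBH4 reduction gives the chroman-4-ol F7, and acid-catalysed dehydration (TsOH, toluene, reflux) gives 8.

**Step 1 (C-prenylation).**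
- What may go wrong: over-alkylation at the second ring position and competing O-alkylation, giving low conversion to the mono-C-prenyl product.
- Fallback, setting out from 1 and returning at 3: Friedel–Crafts alkylation of 1 with 2-methylbut-3-en-2-ol and BF3·OEt2 in dioxane, which generates the prenyl cation under acid instead of alkylating a phenoxide. This fallback makes no compound outside the route (F0).

## Further compounds

F1 | step 10 | 1-[4,6-bis(tert-butyldimethylsilyloxy)-2-hydroxy-3-(3-hydroxy-3-methylbutyl)phenyl]-3-[2,2-dimethyl-7-(prop-2-en-1-yloxy)-2H-chromen-6-yl]-3-hydroxypropan-1-one (racemic) | O=C(CC(O)c1cc2C=CC(C)(C)Oc2cc1OCC=C)c1c(O[Si](C)(C)C(C)(C)C)cc(O[Si](C)(C)C(C)(C)C)c(CCC(C)(C)O)c1O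
F2 | step 10 | rac-5,7-bis(tert-butyldimethylsilyloxy)-2-[2,2-dimethyl-7-(prop-2-en-1-yloxy)-2H-chromen-6-yl]-8-(3-hydroxy-3-methylbutyl)-2,3-dihydro-4H-chromen-4-one | CC(C)(O)CCc1c(O[Si](C)(C)C(C)(C)C)cc(O[Si](C)(C)C(C)(C)C)c2c1OC(c1cc3c(cc1OCC=C)OC(C)(C)C=C3)CC2=O
F3 | step 10 | (2S)-5,7-bis(tert-butyldimethylsilyloxy)-2-[2,2-dimethyl-7-(prop-2-en-1-yloxy)-2H-chromen-6-yl]-8-(3-hydroxy-3-methylbutyl)-2,3-dihydro-4H-chromen-4-one | CC(C)(O)CCc1c(O[Si](C)(C)C(C)(C)C)cc(O[Si](C)(C)C(C)(C)C)c2c1O[C@H](c1cc3c(cc1OCC=C)OC(C)(C)C=C3)CC2=O
F4 | step 10 | (2R,4R)-5,7-bis(tert-butyldimethylsilyloxy)-2-[2,2-dimethyl-7-(prop-2-en-1-yloxy)-2H-chromen-6-yl]-8-(3-hydroxy-3-methylbutyl)-3,4-dihydro-2H-chromen-4-ol | CC(C)(O)CCc1c(O[Si](C)(C)C(C)(C)C)cc(O[Si](C)(C)C(C)(C)C)c2c1O[C@@H](c1cc3c(cc1OCC=C)OC(C)(C)C=C3)C[C@H]2O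
F5 | step 8 | 6-(chloromethyl)-2,2-dimethyl-7-(prop-2-en-1-yloxy)-2H-chromene | CC1(C)C=Cc2cc(CCl)c(OCC=C)cc2O1
F6 | step 4 | 6-bromo-7-hydroxy-2,2-dimethyl-2,3-dihydro-4H-chromen-4-one | CC1(C)CC(=O)c2cc(Br)c(O)cc2O1
F7 | step 4 | 6-bromo-2,2-dimethyl-3,4-dihydro-2H-chromene-4,7-diol (racemic) | CC1(C)CC(O)c2cc(Br)c(O)cc2O1
F0 | step 1 | none | none
A1 | alternative 1 | (2S)-5,7-dihydroxy-2-[7-(methoxymethoxy)-2,2-dimethyl-2H-chromen-6-yl]-8-(3-methyl-3-triethylsilyloxybutyl)-2,3-dihydro-4H-chromen-4-one | CC(C)(CCc1c(O)cc(O)c2c1O[C@H](c1cc3c(cc1OCOC)OC(C)(C)C=C3)CC2=O)O[Si](CC)(CC)CC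
A2 | alternative 1 | (2S)-6-[1-(2,2-dimethyl-4-oxo-4H-1,3-dioxin-6-yl)-4-methyl-4-(triethylsilyloxy)pentyl]-2-[7-(methoxymethoxy)-2,2-dimethyl-2H-chromen-6-yl]-2,3-dihydro-4H-pyran-4-one (side-chain stereocentre undefined) | CC1(C)OC(=O)C=C(O1)C(CCC(C)(C)O[Si](CC)(CC)CC)C1=CC(=O)C[C@@H](c2cc3c(cc2OCOC)OC(C)(C)C=C3)O1
A3 | alternative 2 | (2S)-4-(tert-butyldimethylsilyloxy)-5,7-bis(methoxymethoxy)-2-[7-(methoxymethoxy)-2,2-dimethyl-2H-chromen-6-yl]-8-(3-methyl-3-triethylsilyloxybutyl)-2H-chromene | CC(C)(CCc1c(OCOC)cc(OCOC)c2c1O[C@H](c1cc3c(cc1OCOC)OC(C)(C)C=C3)C=C2O[Si](C)(C)C(C)(C)C)O[Si](CC)(CC)CC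
A4 | alternative 2 | tert-butyl({1-[2-{[(1S)-1-[7-(methoxymethoxy)-2,2-dimethyl-2H-chromen-6-yl]prop-2-en-1-yl]oxy}-4,6-bis(methoxymethoxy)-3-(3-methyl-3-triethylsilyloxybutyl)phenyl]ethenyl}oxy)dimethylsilane | C=C(O[Si](C)(C)C(C)(C)C)c1c(OCOC)cc(OCOC)c(CCC(C)(C)O[Si](CC)(CC)CC)c1O[C@@H](C=C)c1cc2c(cc1OCOC)OC(C)(C)C=C2
A5 | alternative 3 | (2S)-5,7-bis(methoxymethoxy)-2-[7-(methoxymethoxy)-2,2-dimethyl-2H-chromen-6-yl]-8-(3-methyl-3-triethylsilyloxybutyl)-2,3-dihydro-4H-chromen-4-one | CC(C)(CCc1c(OCOC)cc(OCOC)c2c1O[C@H](c1cc3c(cc1OCOC)OC(C)(C)C=C3)CC2=O)O[Si](CC)(CC)CC
A6 | alternative 3 | (3S)-1-[2-fluoro-4,6-bis(methoxymethoxy)-3-(3-methyl-3-triethylsilyloxybutyl)phenyl]-3-hydroxy-3-[7-(methoxymethoxy)-2,2-dimethyl-2H-chromen-6-yl]propan-1-one | CC(C)(CCc1c(OCOC)cc(OCOC)c(C(=O)C[C@H](O)c2cc3c(cc2OCOC)OC(C)(C)C=C3)c1F)O[Si](CC)(CC)CC
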